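**Retrosynthetic overview** (disconnections listed from the first bond made to the last)
- No ring is built: the benzene ring of o-vanillin 1 is carried through and becomes the quinone ring in the last step.
- C=N disconnection: 1 plus tritylhydrazine hydrochloride 2 (freed in the flask to 3) lead to tritylhydrazone 4, the carrier that lets the aldehyde carbon react as a carbanion.
- Key disconnection, side-chain C1'–C2': the azo anion of 4 (nucleophilic former C=O carbon) is joined to 1-iodooctadecane 5 through 6 and 7; N2 and the trityl group leave in the same flask to give phenol 8.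
- C4–O disconnection: para-oxidation of 8 gives the quinone 9.

Assumption: the target has no stereocentre and no stereogenic double bond, so it is achiral and is made as drawn; 2 is taken as a catalogue reagent.

**Step 1**
Reactants: 1 o-vanillin (2-hydroxy-3-methoxybenzaldehyde); 2 tritylhydrazine hydrochloride
Product: 4 (E)-2-methoxy-6-[(2-tritylhydrazinylidene)methyl]phenol (o-vanillin N-tritylhydrazone), via tritylhydrazine 3 (not isolated)
Conditions: NaOAc (1.1 equiv), EtOH, 25 °C, 12 h
Reagents that add atoms: none
Why: Hydrazone formation (aldehyde–hydrazine condensation); NaOAc frees 3 and buffers the medium so the acid-labile N–trityl bond survives, and the E isomer forms as the thermodynamic product held by the O–H···N hydrogen bond, with no stereocentre created.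

**Step 2**
Reactants: 4 o-vanillin N-tritylhydrazone; 5 1-iodooctadecane
Product: 8 2-methoxy-6-nonadecylphenol, via dilithio azo anion 6 (not isolated), via C-alkylated trityl azo phenoxide 7 (not isolated)
Conditions: LiN(iPr)2 (2.2 equiv), THF, −78 °C; then 5 (1.05 equiv), −78 → −20 °C; then EtSH (10 equiv), −20 → 25 °C; H2O work-up
Reagents that add atoms: none
Why: Azo-anion reductive alkylation of an aldehyde tritylhydrazone, a traceless acyl-anion-type umpolung, here run on the phenoxide dianion: the former aldehyde carbon of 6 attacks the primary iodide by SN2 (nitrogen is shielded by the trityl group), and azoalkane 7 then loses N2 homolytically on warming, the benzylic radical taking hydrogen from EtSH and the trityl radical being trapped by EtS•, so the side-chain CH2 is delivered directly and the transient stereocentre of 7 is erased.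

**Step 3**
Reactants: 8 2-methoxy-6-nonadecylphenol
Product: 9 2-methoxy-6-nonadecyl-1,4-benzoquinone (target)
Conditions: (KSO3)2NO (2.5 equiv), KH2PO4, methyltrioctylammonium chloride (5 mol %), CH2Cl2/H2O, 20 °C
Reagents that add atoms: dipotassium nitrosodisulfonate, (KSO3)2NO, [K+].[K+].[O-]S(=O)(=O)N([O])S(=O)(=O)[O-]
Why: Teuber oxidation: one equivalent of the nitroxyl radical abstracts the phenolic hydrogen, a second couples at the free para carbon (both ortho positions are blocked), and loss of HN(SO3K)2 gives the p-quinone, with no stereocentre involved.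

**Compound list**
1 | o-vanillin (2-hydroxy-3-methoxybenzaldehyde) | COc1cccc(C=O)c1O | starting material
2 | tritylhydrazine hydrochloride [(triphenylmethyl)hydrazine hydrochloride] | Cl.NNC(c1ccccc1)(c1ccccc1)c1ccccc1 | starting material
3 | tritylhydrazine (free base) | NNC(c1ccccc1)(c1ccccc1)c1ccccc1 | intermediate
4 | (E)-2-methoxy-6-[(2-tritylhydrazinylidene)methyl]phenol | COc1cccc(/C=N/NC(c2ccccc2)(c2ccccc2)c2ccccc2)c1O | intermediate
5 | 1-iodooctadecane | CCCCCCCCCCCCCCCCCCI | starting material
6 | dilithium salt of 4 (O,N-dilithio azo anion) | [Li+].[Li+].COc1cccc(/C=N/[N-]C(c2ccccc2)(c2ccccc2)c2ccccc2)c1[O-] | intermediate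
7 | lithium 2-methoxy-6-[1-((E)-trityldiazenyl)nonadecyl]phenolate (racemic at C1') | [Li+].COc1cccc(C(CCCCCCCCCCCCCCCCCC)/N=N/C(c2ccccc2)(c2ccccc2)c2ccccc2)c1[O-] | intermediate
8 | 2-methoxy-6-nonadecylphenol | CCCCCCCCCCCCCCCCCCCc1cccc(OC)c1O | intermediate
9 | 2-methoxy-6-nonadecyl-1,4-benzoquinone | CCCCCCCCCCCCCCCCCCCC1=CC(=O)C=C(OC)C1=O | target

**Total step count:** 3. **Longest linear sequence:** 3 (1 → 4 → 8 → 9).

**Steps most likely to fail, with fallbacks**

Step 2 (highest risk). The step is run on an unprotected phenoxide dianion, which is the untested element. N-alkylation, base-induced azo-to-hydrazone tautomerisation of 7, or in-cage recombination of the benzylic radical and the trityl radical could each cut the yield. The fallback sets out from 1 and comes back at 8. Thioacetalisation of 1 with propane-1,3-dithiol (BF3·OEt2, CH2Cl2, 0 °C) gives 2-(1,3-dithian-2-yl)-6-methoxyphenol F1. Double deprotonation (n-BuLi 2.2 equiv, THF, −30 °C) gives the O,C-dilithio derivative of the dithiane F2. This is alkylated with 5 to give, after aqueous work-up, 2-methoxy-6-(2-octadecyl-1,3-dithian-2-yl)phenol F3. Raney Ni in EtOH at reflux then removes the sulfur to give 8.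

Step 3. The waxy phenol must be oxidised across two phases and may react slowly or over-oxidise. The fallback sets out from 8 and comes back at 9. Para-formylation (hexamethylenetetramine, CF3CO2H, reflux, then aqueous HCl; Duff reaction) gives 4-hydroxy-3-methoxy-5-nonadecylbenzaldehyde F4. Dakin oxidation (H2O2, NaOH, THF/H2O, 0 °C, then acidification) gives 2-methoxy-6-nonadecylbenzene-1,4-diol F5. Ag2O (Et2O, MgSO4, 20 °C) oxidises this to 9.

Step 1. The bulky, acid-labile hydrazine may condense slowly or lose its trityl group. The fallback sets out from 1 and comes back at 4. Addition of 1 to excess N2H4·H2O in EtOH at 0 °C (the excess suppresses azine formation) gives (E)-2-(hydrazinylidenemethyl)-6-methoxyphenol F6. N-tritylation with Ph3CCl and Et3N in CH2Cl2 at 0 °C then gives 4.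

**Further compounds**
F1 | step 2 | 2-(1,3-dithian-2-yl)-6-methoxyphenol | COc1cccc(C2SCCCS2)c1O
F2 | step 2 | dilithium salt of F1 (O,C-dilithio dithiane) | [Li+].[Li+].COc1cccc([C-]2SCCCS2)c1[O-]
F3 | step 2 | 2-methoxy-6-(2-octadecyl-1,3-dithian-2-yl)phenol | CCCCCCCCCCCCCCCCCCC1(SCCCS1)c1cccc(OC)c1O
F4 | step 3 | 4-hydroxy-3-methoxy-5-nonadecylbenzaldehyde | CCCCCCCCCCCCCCCCCCCc1cc(C=O)cc(OC)c1O
F5 | step 3 | 2-methoxy-6-nonadecylbenzene-1,4-diol | CCCCCCCCCCCCCCCCCCCc1cc(O)cc(OC)c1O
F6 | step 1 | (E)-2-(hydrazinylidenemethyl)-6-methoxyphenol | COc1cccc(/C=N/N)c1O
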